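## The problem

Compound 24 is a C20 methyl ester in which C13–C17 form a cyclopentane. C13 carries the (5Z,8Z,11Z)-triene chain that ends in the ester, C17 carries a 1-chloropropyl group (C18–C20), and C14/C15 are bridged by a cis-fused epoxide. Five stereocentres must be set: C13 and C17 trans on the ring, the epoxide oxygen on the face of the C17 arm and opposite the C13 chain, and the exocyclic C18 (S) bearing chlorine. C17 can control C13, because trans is the more stable arrangement of the two vicinal substituents, and a hydroxyl on C18 can control the epoxide face. C18 lies outside the ring and needs reagent control. The chain is a skipped triene with two doubly allylic methylenes and a Z-alkene directly on the ring, which rules out strong base, radical conditions and late oxidation. The epoxide is sensitive to acid and nucleophiles, the secondary chloride is prone to elimination, and once oxygen sits on C14 any carbonyl at C12 would invite β-elimination through C13–H. The order is therefore fixed: C12 must stop being a carbonyl before C14 is oxidised, and chlorine and the triene come last. The enabling feature is that C13–C17 plus C12 and C18 make seven carbons. With C12 placed as a ring carbonyl between C13 and C14, the core is a cyclohex-2-enone bearing the C18 carboxyl at its 5-position, which is the reduction product of 3-methoxybenzoic acid 1. A 1,2-shift of C14 from C12 to C13 contracts it to the cyclopentene with C14=C15 already in place for the epoxide.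

## Retrosynthesis

**24 to 19 and 22.** The three Z-alkenes are taken back to the alkynes of triyne 23, and the C10–C11 bond is cut between terminal alkyne 19 and propargylic chloride 22. The neighbouring cut, a Z-selective Wittig reaction at C11=C12, would need a C12 aldehyde on a ring that already holds the epoxide, or an epoxidation in the presence of three chain alkenes. The alkyne route lets the ring be oxidised while it has a single alkene. Compound 19 holds all five stereocentres in ten carbons. The forward steps need a copper-mediated coupling that tolerates epoxide and chloride, and a semihydrogenation that stops at the triene.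

**22 to 20 and 21.** The C6–C7 bond is cut, giving methyl hex-5-ynoate 20 and 1,4-dichlorobut-2-yne 21. Both are commercial, and the second chloride of 21 becomes the leaving group for the next coupling, so no functional-group change is needed between the two couplings. The forward reaction must stop at monosubstitution.

**19 to 17.** The C18–Cl bond is traced to the C18 alcohol of 18 with inversion, and the epoxide of 18 to the alkene of 17. The same hydroxyl serves twice: it first delivers the oxidant to the ring face of the C17 arm and is then replaced by chloride. Chlorinating first would leave the epoxidation to two opposing steric effects. The forward steps need a directed epoxidation and an SN2 chlorination that leaves the epoxide alone.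

**17 to 14.** The C18–C19 bond is cut: ethyl is added to aldehyde 16 under catalyst control. Reduction of an ethyl ketone was considered, but a ketone flanked by ethyl and a secondary ring carbon is a poorer substrate for reagent control than an α-branched aldehyde is for catalytic ethylation. Aldehyde 16 comes from tert-butyl ester 14 through alcohol 15.

**14 to 12.** C11 is removed: the ethynyl group comes from the methyl ester of diester 12 through aldehyde 13. This is done before any oxygen is placed on C14 and while the tert-butyl ester still masks C18. The forward step must distinguish the two esters and must not enolise the β,γ-unsaturated aldehyde for long.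

**12 to 9.** The C13–C14 bond is cut and C12 is re-inserted between C13 and C14, which gives the six-membered diazo ketone 9. This cut gives the ring, the alkene at the right place and two different carboxyl groups at once. Opening any other ring bond leads to acyclic precursors with no such simplification. The enone is also what places the diazo group: only the α′-carbon C13 can be enolised kinetically. The forward reaction is a Wolff ring contraction in which C14 must migrate and C13 must end up trans to C17.

**9 to 1.** The diazo group is removed to give enone ester 7. Its acid 6 is obtained from salt 5 of racemic acid 3 with 1-phenylethylamine 4. Acid 3 comes from 3-methoxybenzoic acid 1 by Birch reduction and hydrolysis through dihydro acid 2. A cheap arene supplies all seven carbons, and the only stereocentre to be resolved (C17) cannot racemise through the enone.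

## Roads not taken

Alternative 1: The ring is cut at C13–C17 and the chlorine is traced to a cyclopropane bond C13–C18, so the precursor is the open-chain (6Z)-diazo keto ester A2. In the forward key step, CuOTf with a chiral bis(oxazoline), or a chiral dirhodium tetracarboxylate related to Rh2(OAc)4, would turn A2 into a carbenoid that adds across C17=C18 and gives the bicyclic keto ester A1. Chloride would later open the C13–C18 bond with inversion.
- Merits: one step makes the ring and three contiguous centres, and the Z-alkene geometry is translated into the C17/C18 relation. Chlorine enters stereospecifically without a reagent-controlled carbinol. C13 then sits between ketone and ester, where equilibration to trans is free of the double-bond migration that threatens step 5 here. In these respects it is the better road.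
- Weak points for 24: acceptor/acceptor carbenoids of this kind usually cyclopropanate with only moderate enantiocontrol, and the whole absolute configuration would rest on that. The opened product is a γ-chloro β-keto ester whose enolate can re-close the cyclopropane, so the chlorine is at risk in every basic step. The ring carbonyl ends up at C14, so the epoxide would have to be built from a ketone by functionalising C15 and controlling two more centres, while enolisation prefers C13.
- Comparison: against its elegance at C17/C18, the chosen plan sets an alkene delivered exactly at C14=C15, absolute configuration from a crystalline resolved acid, and chlorine introduced after the last strongly basic step.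

Alternative 2: C13–C17 and C18–Cl are cut together, leading to the open-chain silyl ether A4, in which C13/C14 are a propargylic epoxide (alkyne complexed to Co2(CO)6) and C17=C18 is a Z-alkene. TiCl4 would ionise the epoxide at C13 to the cobalt-stabilised propargylic cation, C17 would attack it, and chloride would be delivered to C18, giving A3 as its cobalt complex.
- Merits: it follows the likely biogenesis and forms the ring, C13, C17, C18 and the C–Cl bond in one operation, from a precursor that already carries the alkyne for the chain. It is the shortest of the four plans, and chlorine needs no separate inversion.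
- Weak points: three selectivities must hold at once, and none is enforced by the substrate. These are five- against six-membered closure (C17 or C18 attacking, both giving secondary cations), the face of a planar cation at C13, and anti capture of chloride at C18 before hydride shift or elimination. As drawn, the two oxygens of A3 lie on the same ring face, so the epoxide cannot be closed directly and one carbon must first be inverted. Decomplexation adds a step.
- Comparison: the chosen plan is longer, but each stereocentre is set by a separate, well-understood control element. That is what it sets against the brevity of this road.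

Alternative 3: No ring bond is cut. The ring is taken as the C2-symmetric trans keto diester A7, whose enol triflate (the same compound from either α-carbon) is reduced to the alkene and hydrolysed to the trans diacid A6. The key step is iodolactonisation of A6: the C17 carboxylate adds to C15 anti to iodine on C14 and closes the bridged lactone A5.
- Merits: the trans C13/C17 relation is present from the start, set while neither α-carbon is allylic, so the equilibration risk of step 5 does not arise. The lactone fixes oxygen on the face of the C17 arm by geometry rather than by a directing effect, and it tells the two carboxyls apart. On the first point it is better than the chosen plan, and on the second at least equal.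
- Weak points: in A5 a leaving group sits on C14 while C12 is still a carboxyl. Every later step that takes C12 to the aldehyde or alkyne level therefore runs with iodide or epoxide oxygen β to an enolisable carbonyl, which invites elimination through C13–H. The enantiopure keto diester needs its own resolution or asymmetric entry. Triflation, reduction, hydrolysis and lactonisation only reach the point that ring contraction reaches in one step with the carboxyls already different.
- Comparison: the chosen plan answers with shorter access to a differentiated alkene diester and an order of events in which C12 is already an alkyne before C14 is oxidised.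

Key step: step 5

Assumption for step 2: the enantiomer of 1-phenylethylamine whose salt with the (R)-acid is the less soluble one can be found by trial.
Assumption for step 9: the (1S,2S)-bis(sulfonamide) ligand is taken to direct ethyl to the Re face of 16, by analogy with its antipode, which adds to the Si face of simple aldehydes.

## Route

Step 1
Reactants: 1 3-methoxybenzoic acid
Product: 3 rac-5-oxocyclohex-3-ene-1-carboxylic acid, via dihydro acid 2 (not isolated)
Conditions: Na, NH3(l), THF, −78 to −33 °C; NH4Cl; then 1 M HCl, THF–H2O, rt
Reagents that add atoms: water, O
Why: Birch reduction of the benzoate protonates the carboxyl-bearing carbon and the carbon para to it and leaves the methoxy group on a double bond (enol ether 2); dilute acid hydrolyses the enol ether, and the first-formed β,γ-enone moves into conjugation with the ketone through its dienol, a path that never involves the carboxyl-bearing carbon. Mild acid at room temperature is chosen so that the further shift to the doubly conjugated, achiral 3-oxocyclohex-1-ene acid does not set in; the product is racemic.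

Step 2
Reactants: 3 rac-5-oxocyclohex-3-ene-1-carboxylic acid; 4 1-phenylethylamine
Product: 5 1-phenylethanaminium (1R)-5-oxocyclohex-3-ene-1-carboxylate
Conditions: 4 (1 equiv, enantiomer chosen for the (R)-acid), EtOAc–EtOH, crystallise; recrystallise
Reagents that add atoms: none
Why: Classical resolution through diastereomeric salts; the stereocentre is α only to the carboxylate and is not acidified by the enone, so it does not racemise, and the ammonium ion is not a conjugate-addition donor.

Step 3
Reactants: 5 1-phenylethanaminium (1R)-5-oxocyclohex-3-ene-1-carboxylate
Product: 7 tert-butyl (1R)-5-oxocyclohex-3-ene-1-carboxylate, via free acid 6 (not isolated)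
Conditions: 1 M HCl/EtOAc partition; then Cl3CC(=NH)Ot-Bu, BF3·OEt2 (cat.), CH2Cl2–cyclohexane, rt
Reagents that add atoms: tert-butyl 2,2,2-trichloroacetimidate, CC(C)(C)OC(=N)C(Cl)(Cl)Cl
Why: Aqueous acid frees the acid, and the trichloroacetimidate transfers a tert-butyl cation to the carboxyl group under Lewis acid catalysis without base, so neither the enone nor the stereocentre is disturbed. The tert-butyl ester resists enolate chemistry and low-temperature hydride and differs from the methyl ester made in step 5.

Step 4
Reactants: 7 tert-butyl (1R)-5-oxocyclohex-3-ene-1-carboxylate
Product: 9 tert-butyl (1R)-2-diazo-3-oxocyclohex-4-ene-1-carboxylate, via trifluoroacetyl ketone 8 (not isolated)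
Conditions: LiN(SiMe3)2, THF, −78 °C; CF3CO2CH2CF3; then MsN3, Et3N, H2O (1 equiv), MeCN, rt
Reagents that add atoms: methanesulfonyl azide, CS(=O)(=O)N=[N+]=[N-]
Why: The lithium amide removes the α′-proton of the enone under kinetic control (cross-conjugated enolate; the ester α-proton is far less acidic), Claisen-type trifluoroacetylation activates that carbon, and Regitz diazo transfer with loss of the trifluoroacetyl group (deacylative diazo transfer) puts the diazo group on C13 only. C17 is not touched.

Step 5
Reactants: 9 tert-butyl (1R)-2-diazo-3-oxocyclohex-4-ene-1-carboxylate
Product: 12 1-tert-butyl 2-methyl (1R,2R)-cyclopent-3-ene-1,2-dicarboxylate, via ketene 10 (not isolated), via cis diester 11 (not isolated)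
Conditions: hν (Pyrex, λ > 300 nm), MeOH, 0 °C; then NaOMe (0.1 equiv), 0 °C; AcOH quench
Reagents that add atoms: methanol, CO
Why: Irradiation of the s-cis-locked cyclic diazo ketone expels N2 and, in concert, the alkenyl carbon C14 shifts from the carbonyl carbon C12 to the carbene carbon C13 (Wolff rearrangement), which forms the C13–C14 bond and turns C12 into an exocyclic ketene (10). Methanol adds to the ketene to give the ester dienol, which tautomerises to the β,γ-unsaturated methyl ester. The closest known reaction type is the photochemical Wolff ring contraction of cyclic 2-diazo ketones in alcohols, including 6-diazocyclohex-2-enones and the related quinone diazides. The five-membered ring is closed by ring contraction through this 1,2-shift, not by cyclisation of a chain, so no exo/endo choice arises and the alkene stays at C14=C15. C17 is a spectator and keeps the configuration fixed by the resolution. The new stereocentre C13 is protonated without useful control and probably in favour of cis diester 11; the catalytic methoxide added afterwards equilibrates only this doubly activated position (ester α and allylic) through the dienolate, and the bulky tert-butyl ester on C17 makes the trans diester the favoured epimer. The step needs migration of C14 to win over 1,2-hydride shift from C17 and O–H insertion, which the photochemical, s-cis-constrained pathway secures, and it needs re-protonation at C13 rather than C15, which is kinetically preferred and is the reason for low temperature, catalytic base and an early acid quench.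

Step 6
Reactants: 12 1-tert-butyl 2-methyl (1R,2R)-cyclopent-3-ene-1,2-dicarboxylate
Product: 14 tert-butyl (1R,2R)-2-ethynylcyclopent-3-ene-1-carboxylate, via aldehyde 13 (not isolated)
Conditions: i-Bu2AlH (1.05 equiv), CH2Cl2, −78 °C; then MeOH, K2CO3, MeC(O)C(N2)P(O)(OMe)2, −78 °C to rt
Reagents that add atoms: dimethyl (1-diazo-2-oxopropyl)phosphonate, COP(=O)(OC)C(=[N+]=[N-])C(C)=O
Why: At −78 °C the hydride reduces the unhindered methyl ester to a stable aluminium hemiacetal and leaves the tert-butyl ester; methanolic carbonate then releases aldehyde 13 in the presence of the Ohira–Bestmann reagent, which converts it to the terminal alkyne (Seyferth–Gilbert homologation) without isolation of the sensitive β,γ-unsaturated aldehyde. No stereocentre is formed, and any enolisation at C13 returns the same, more stable trans isomer.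

Step 7
Reactants: 14 tert-butyl (1R,2R)-2-ethynylcyclopent-3-ene-1-carboxylate
Product: 15 [(1R,2R)-2-ethynylcyclopent-3-en-1-yl]methanol
Conditions: LiAlH4, Et2O, 0 °C
Reagents that add atoms: none
Why: LiAlH4 reduces the tert-butyl ester to the primary alcohol; the isolated alkene and the terminal alkyne are inert to it at 0 °C.

Step 8
Reactants: 15 [(1R,2R)-2-ethynylcyclopent-3-en-1-yl]methanol
Product: 16 (1R,2R)-2-ethynylcyclopent-3-ene-1-carbaldehyde
Conditions: Dess–Martin periodinane, CH2Cl2, 0 °C to rt
Reagents that add atoms: none
Why: Dess–Martin oxidation stops at the aldehyde under near-neutral conditions; the α-centre C17 already has the more stable trans arrangement and the alkene is γ,δ to the carbonyl, so neither epimerisation nor conjugation is a concern.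

Step 9
Reactants: 16 (1R,2R)-2-ethynylcyclopent-3-ene-1-carbaldehyde
Product: 17 (1R)-1-[(1R,2R)-2-ethynylcyclopent-3-en-1-yl]propan-1-ol
Conditions: Et2Zn (2 equiv), Ti(Oi-Pr)4 (1.2 equiv), (1S,2S)-N,N′-bis(trifluoromethanesulfonyl)cyclohexane-1,2-diamine (5 mol%), toluene, −20 °C
Reagents that add atoms: diethylzinc, CC[Zn]CC
Why: Catalytic enantioselective addition of diethylzinc to an aldehyde with a titanium bis(sulfonamide) catalyst; the chiral catalyst rather than the ring should decide the face and deliver ethyl to the Re face of the carbonyl, giving the (R)-carbinol at C18. α-Branched aliphatic aldehydes are good substrates for this reaction, and the alkyne and alkene do not interfere.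

Step 10
Reactants: 17 (1R)-1-[(1R,2R)-2-ethynylcyclopent-3-en-1-yl]propan-1-ol
Product: 18 (1R)-1-[(1R,2R,3R,5S)-2-ethynyl-6-oxabicyclo[3.1.0]hexan-3-yl]propan-1-ol
Conditions: VO(acac)2 (cat.), t-BuOOH (in decane), CH2Cl2, 0 °C to rt
Reagents that add atoms: tert-butyl hydroperoxide, CC(C)(C)OO
Why: Vanadium-catalysed, hydroxyl-directed epoxidation: the C18 alkoxide bound to the metal peroxide delivers oxygen to the ring face that carries the C17 side chain, which is also the face remote from the alkynyl group on C13, so both effects point to the required epoxide (C14 R, C15 S). The terminal alkyne is not oxidised, and the syn epoxide cannot be opened by its own hydroxyl.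

Step 11
Reactants: 18 (1R)-1-[(1R,2R,3R,5S)-2-ethynyl-6-oxabicyclo[3.1.0]hexan-3-yl]propan-1-ol
Product: 19 (1R,2R,3R,5S)-3-[(1S)-1-chloropropyl]-2-ethynyl-6-oxabicyclo[3.1.0]hexane
Conditions: PPh3, CCl4, NaHCO3, MeCN, 60 °C
Reagents that add atoms: carbon tetrachloride, ClC(Cl)(Cl)Cl
Why: Appel reaction: the alkoxyphosphonium ion is displaced by chloride in an SN2 step with inversion, turning the (R)-alcohol into the (S)-chloride. Solid NaHCO3 keeps the medium neutral, conditions under which epoxy alcohols are routinely converted to epoxy chlorides.

Step 12
Reactants: 20 methyl hex-5-ynoate; 21 1,4-dichlorobut-2-yne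
Product: 22 methyl 10-chlorodeca-5,8-diynoate
Conditions: CuI, NaI, K2CO3, DMF, rt; 21 in excess (4 equiv)
Reagents that add atoms: none
Why: Copper-mediated coupling of a terminal alkyne with a propargylic halide (iodide exchange in situ) gives the skipped diyne by SN2 displacement; the excess of the symmetrical dihalide 21 keeps the reaction at monosubstitution and leaves one chloride for step 13.

Step 13
Reactants: 19 (1R,2R,3R,5S)-3-[(1S)-1-chloropropyl]-2-ethynyl-6-oxabicyclo[3.1.0]hexane; 22 methyl 10-chlorodeca-5,8-diynoate
Product: 23 methyl 12-[(1R,2R,3R,5S)-3-[(1S)-1-chloropropyl]-6-oxabicyclo[3.1.0]hexan-2-yl]dodeca-5,8,11-triynoate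
Conditions: CuI, NaI, Cs2CO3, DMF, rt
Reagents that add atoms: none
Why: The same copper-mediated propargylation; the copper acetylide of 19 is formed with carbonate, which is too weak a base to touch the epoxide, the secondary chloride or the doubly propargylic methylenes, and the skipped triyne forms at room temperature.

Step 14
Reactants: 23 methyl 12-[(1R,2R,3R,5S)-3-[(1S)-1-chloropropyl]-6-oxabicyclo[3.1.0]hexan-2-yl]dodeca-5,8,11-triynoate
Product: 24 methyl (5Z,8Z,11Z)-12-[(1R,2S,3R,5S)-3-[(1S)-1-chloropropyl]-6-oxabicyclo[3.1.0]hexan-2-yl]dodeca-5,8,11-trienoate
Conditions: H2 (1 atm), Pd/CaCO3 poisoned with Pb(OAc)2 (Lindlar catalyst), quinoline, EtOAc, 0 °C to rt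
Reagents that add atoms: none
Why: Lindlar semihydrogenation adds hydrogen syn to each triple bond on the poisoned palladium surface and gives the three Z-alkenes; quinoline suppresses over-reduction, and the epoxide, the alkyl chloride and the ester are inert. The descriptor at ring C2 changes from R to S only because the priority of the side chain changes.

## Compound list

1 | 3-methoxybenzoic acid | COc1cccc(C(=O)O)c1 | starting material
2 | 3-methoxycyclohexa-2,5-diene-1-carboxylic acid (racemic) | COC1=CC(C(=O)O)C=CC1 | intermediate (not isolated)
3 | rac-5-oxocyclohex-3-ene-1-carboxylic acid | O=C1C=CCC(C(=O)O)C1 | intermediate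
4 | 1-phenylethylamine (one enantiomer, drawn here and in 5 without its configuration) | CC(N)c1ccccc1 | starting material
5 | 1-phenylethanaminium (1R)-5-oxocyclohex-3-ene-1-carboxylate | O=C1C=CC[C@@H](C(=O)[O-])C1.CC([NH3+])c1ccccc1 | intermediate
6 | (1R)-5-oxocyclohex-3-ene-1-carboxylic acid | O=C1C=CC[C@@H](C(=O)O)C1 | intermediate (not isolated)
7 | tert-butyl (1R)-5-oxocyclohex-3-ene-1-carboxylate | O=C1C=CC[C@@H](C(=O)OC(C)(C)C)C1 | intermediate
8 | tert-butyl (1R)-3-oxo-2-(trifluoroacetyl)cyclohex-4-ene-1-carboxylate (enolised, C2 not defined) | O=C1C=CC[C@@H](C(=O)OC(C)(C)C)C1C(=O)C(F)(F)F | intermediate (not isolated)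
9 | tert-butyl (1R)-2-diazo-3-oxocyclohex-4-ene-1-carboxylate | O=C1C=CC[C@@H](C(=O)OC(C)(C)C)C1=[N+]=[N-] | intermediate
10 | tert-butyl (1R)-2-(oxomethylidene)cyclopent-3-ene-1-carboxylate (vinylketene) | O=C=C1C=CC[C@H]1C(=O)OC(C)(C)C | intermediate (not isolated)
11 | 1-tert-butyl 2-methyl (1R,2S)-cyclopent-3-ene-1,2-dicarboxylate (cis) | CC(C)(C)OC(=O)[C@@H]1CC=C[C@@H]1C(=O)OC | intermediate (not isolated)
12 | 1-tert-butyl 2-methyl (1R,2R)-cyclopent-3-ene-1,2-dicarboxylate (trans) | CC(C)(C)OC(=O)[C@@H]1CC=C[C@H]1C(=O)OC | intermediate
13 | tert-butyl (1R,2R)-2-formylcyclopent-3-ene-1-carboxylate | CC(C)(C)OC(=O)[C@@H]1CC=C[C@H]1C=O | intermediate (not isolated)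
14 | tert-butyl (1R,2R)-2-ethynylcyclopent-3-ene-1-carboxylate | CC(C)(C)OC(=O)[C@@H]1CC=C[C@H]1C#C | intermediate
15 | [(1R,2R)-2-ethynylcyclopent-3-en-1-yl]methanol | OC[C@@H]1CC=C[C@H]1C#C | intermediate
16 | (1R,2R)-2-ethynylcyclopent-3-ene-1-carbaldehyde | O=C[C@@H]1CC=C[C@H]1C#C | intermediate
17 | (1R)-1-[(1R,2R)-2-ethynylcyclopent-3-en-1-yl]propan-1-ol | CC[C@@H](O)[C@@H]1CC=C[C@H]1C#C | intermediate
18 | (1R)-1-[(1R,2R,3R,5S)-2-ethynyl-6-oxabicyclo[3.1.0]hexan-3-yl]propan-1-ol | CC[C@@H](O)[C@@H]1C[C@@H]2O[C@@H]2[C@H]1C#C | intermediate
19 | (1R,2R,3R,5S)-3-[(1S)-1-chloropropyl]-2-ethynyl-6-oxabicyclo[3.1.0]hexane | CC[C@H](Cl)[C@@H]1C[C@@H]2O[C@@H]2[C@H]1C#C | intermediate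
20 | methyl hex-5-ynoate | C#CCCCC(=O)OC | starting material
21 | 1,4-dichlorobut-2-yne | ClCC#CCCl | starting material
22 | methyl 10-chlorodeca-5,8-diynoate | COC(=O)CCCC#CCC#CCCl | intermediate
23 | methyl 12-[(1R,2R,3R,5S)-3-[(1S)-1-chloropropyl]-6-oxabicyclo[3.1.0]hexan-2-yl]dodeca-5,8,11-triynoate | CC[C@H](Cl)[C@@H]1C[C@@H]2O[C@@H]2[C@H]1C#CCC#CCC#CCCCC(=O)OC | intermediate
24 | methyl (5Z,8Z,11Z)-12-[(1R,2S,3R,5S)-3-[(1S)-1-chloropropyl]-6-oxabicyclo[3.1.0]hexan-2-yl]dodeca-5,8,11-trienoate (CNP0141251.1) | CC[C@H](Cl)[C@@H]1C[C@@H]2O[C@@H]2[C@H]1/C=C\C/C=C\C/C=C\CCCC(=O)OC | target

## Step count and least certain steps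

Total: 14 steps. Longest linear sequence: 13 steps (steps 1–11, 13 and 14, from 1); step 12 is the one-step branch to 22.

**Step 5 (key step).** The most likely failure is in the equilibration: the dienolate can be re-protonated at C15 instead of C13, which moves the double bond into conjugation with the methyl ester. This competes with the wanted epimerisation and has the greater thermodynamic driving force, so the trans diester is available only in a kinetic window. In the photolysis itself, 1,2-hydride shift from C17 to the carbene carbon followed by aromatisation, and O–H insertion into the solvent, can compete with the shift of C14. The fallback avoids both the carbene and the protonation at C13 by using a stereospecific 1,2-shift onto a configured carbon. It sets out from 7 and returns at 13.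
- The kinetic lithium enolate of 7 (LiN(SiMe3)2, −78 °C) is brominated with NBS anti to the ester group, giving tert-butyl (1S,2S)-2-bromo-3-oxocyclohex-4-ene-1-carboxylate F1.
- Luche reduction (NaBH4, CeCl3·7H2O, MeOH, −78 °C) with hydride approaching anti to bromine should give the cis bromohydrin tert-butyl (1S,2S,3R)-2-bromo-3-hydroxycyclohex-4-ene-1-carboxylate F2.
- Ag2CO3-assisted semipinacol rearrangement of F2 moves C14 from C12 to C13 with inversion at C13 and gives aldehyde 13 with the trans arrangement, which enters the Ohira–Bestmann stage of step 6.

**Step 6.** The likely failure is enolisation of the β,γ-unsaturated aldehyde under the basic homologation conditions, with migration of the double bond into conjugation, together with over-reduction of the methyl ester. The fallback sets out from 12 and returns at 14. Aldehyde 13 is isolated after the i-Bu2AlH reduction and converted under non-basic conditions (CBr4, PPh3, Zn, CH2Cl2, 0 °C) into tert-butyl (1R,2R)-2-(2,2-dibromoethenyl)cyclopent-3-ene-1-carboxylate F3. Corey–Fuchs treatment with n-BuLi (2 equiv, THF, −78 °C) then gives 14, since bromine–lithium exchange and carbenoid rearrangement should outrun addition to the tert-butyl ester.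

**Step 9.** The likely failure is poor facial selectivity if the preference of the α-stereocentre C17 opposes the catalyst (mismatched pairing). The fallback sets out from 16 and returns at 17. Addition of EtMgBr gives 17 together with its epimer (1S)-1-[(1R,2R)-2-ethynylcyclopent-3-en-1-yl]propan-1-ol F4. The mixture is oxidised (Dess–Martin periodinane) to 1-[(1R,2R)-2-ethynylcyclopent-3-en-1-yl]propan-1-one F5. Corey–Bakshi–Shibata reduction with the (S)-2-methyl oxazaborolidine and catecholborane, which tolerates the alkene, then gives 17.

**Step 11.** The likely failure is a slow SN2 displacement at the hindered carbinol, which gives time for elimination toward C17=C18 or C18=C19 and for attack of the syn epoxide oxygen on the activated C18, followed by chloride opening of the resulting oxonium ion.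

**Step 14.** The likely failure is over-reduction and partial isomerisation: the triple bond at the ring (C11≡C12) is the most hindered and reacts last, while the skipped dienes formed first stay on the catalyst. The fallback reduces the chain before coupling, so that only one alkyne remains for the last step. It sets out from 22 and 19 and returns at 24.
- 22 is semihydrogenated over Ni2B (from Ni(OAc)2 and NaBH4, ethylenediamine, H2, EtOH) to methyl (5Z,8Z)-10-chlorodeca-5,8-dienoate F6.
- F6 is coupled with 19 (CuI, NaI, Cs2CO3, DMF) to give methyl (5Z,8Z)-12-[(1R,2R,3R,5S)-3-[(1S)-1-chloropropyl]-6-oxabicyclo[3.1.0]hexan-2-yl]dodeca-5,8-dien-11-ynoate F7.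
- Semihydrogenation of the single remaining triple bond of F7 over the Pd/CaCO3–Pb(OAc)2 catalyst gives 24.

## Further compounds

F1 | step 5 | tert-butyl (1S,2S)-2-bromo-3-oxocyclohex-4-ene-1-carboxylate | O=C1C=CC[C@@H](C(=O)OC(C)(C)C)[C@@H]1Br
F2 | step 5 | tert-butyl (1S,2S,3R)-2-bromo-3-hydroxycyclohex-4-ene-1-carboxylate | O[C@@H]1C=CC[C@@H](C(=O)OC(C)(C)C)[C@@H]1Br
F3 | step 6 | tert-butyl (1R,2R)-2-(2,2-dibromoethenyl)cyclopent-3-ene-1-carboxylate | CC(C)(C)OC(=O)[C@@H]1CC=C[C@H]1C=C(Br)Br
F4 | step 9 | (1S)-1-[(1R,2R)-2-ethynylcyclopent-3-en-1-yl]propan-1-ol | CC[C@H](O)[C@@H]1CC=C[C@H]1C#C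
F5 | step 9 | 1-[(1R,2R)-2-ethynylcyclopent-3-en-1-yl]propan-1-one | CCC(=O)[C@@H]1CC=C[C@H]1C#C
F6 | step 14 | methyl (5Z,8Z)-10-chlorodeca-5,8-dienoate | COC(=O)CCC/C=C\C/C=C\CCl
F7 | step 14 | methyl (5Z,8Z)-12-[(1R,2R,3R,5S)-3-[(1S)-1-chloropropyl]-6-oxabicyclo[3.1.0]hexan-2-yl]dodeca-5,8-dien-11-ynoate | CC[C@H](Cl)[C@@H]1C[C@@H]2O[C@@H]2[C@H]1C#CC/C=C\C/C=C\CCCC(=O)OC
A1 | alternative 1 | methyl endo-6-ethyl-2-oxobicyclo[3.1.0]hexane-1-carboxylate | CC[C@@H]1[C@@H]2CCC(=O)[C@]12C(=O)OC
A2 | alternative 1 | methyl (6Z)-2-diazo-3-oxonon-6-enoate | CC/C=C\CCC(=O)C(=[N+]=[N-])C(=O)OC
A3 | alternative 2 | 5-[(tert-butyldimethylsilyl)oxy]-3-[(1S)-1-chloropropyl]-2-[(trimethylsilyl)ethynyl]cyclopentan-1-ol (free alkyne drawn; formed as its Co2(CO)6 complex) | CC[C@H](Cl)[C@@H]1C[C@H](O[Si](C)(C)C(C)(C)C)[C@H](O)[C@H]1C#C[Si](C)(C)C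
A4 | alternative 2 | tert-butyl(dimethyl){[(3Z)-1-{3-[(trimethylsilyl)ethynyl]oxiran-2-yl}hex-3-en-1-yl]oxy}silane (trans epoxide, free alkyne drawn; used as its Co2(CO)6 complex) | CC/C=C\C[C@H](O[Si](C)(C)C(C)(C)C)[C@@H]1O[C@H]1C#C[Si](C)(C)C
A5 | alternative 3 | 6-iodo-3-oxo-2-oxabicyclo[2.2.1]heptane-5-carboxylic acid | O=C1O[C@H]2C[C@@H]1[C@H](C(=O)O)[C@@H]2I
A6 | alternative 3 | (1R,2R)-cyclopent-3-ene-1,2-dicarboxylic acid | OC(=O)[C@@H]1CC=C[C@H]1C(=O)O
A7 | alternative 3 | dimethyl (1R,2R)-4-oxocyclopentane-1,2-dicarboxylate | COC(=O)[C@@H]1CC(=O)C[C@H]1C(=O)OC
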